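A chemist has Qe, Ze, two earlier runs and a set of flasks to rank, and I reckon them here.

| flask | Qe | Ze | temperature | remark | time |
|---|---|---|---|---|---|
| south-west | 0.050 M | 2 equiv | 90 °C | run made earlier |  |
| north-east | 0.050 M | 1 equiv | 90 °C | run made earlier |  |
| alpha | 0.050 M | 2.00 equiv | 90 °C | everything together at the start | 5.0 h |
| eta | 0.050 M | 2.00 equiv (fed, over 3.0 h) |  | the addition at 50 °C, then warmed to 90 °C; the feed brings no volume worth counting | 5.0 h |
| delta | 0.050 M (fed, over 3.0 h) | 2.00 equiv | 90 °C | all else is in the flask from the start; the feed brings no volume worth counting | 5.0 h |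
| gamma | 0.050 M | 2.00 equiv (fed, over 3.0 h) | 90 °C | all else is in the flask from the start; the feed brings no volume worth counting | 5.0 h |

south-west run (percent of the Qe charged)

| time / h | Aj / % |
|---|---|
| 0.667 | 49.1 |
| 2.00 | 79.0 |
| 3.00 | 87.9 |
| 5.00 | 93.9 |

north-east run (percent of the Qe charged)

| time / min | Aj / % |
|---|---|
| 12.0 | 12.4 |
| 30.0 | 20.6 |
| 60.0 | 34.9 |
| 90.0 | 45.1 |

(each reading ± 1 percentage point)

* the flask that comes out highest in amount of Aj, in percent of the Qe charged, or "all alike" when all lie within 1.5 percentage points (alpha / eta / delta / gamma / all alike)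
* Aj at the end, in percent of the Qe charged, alpha
* Aj at the end, in percent of the Qe charged, eta
* Aj at the end, in percent of the Qe charged, delta
* Aj at the end, in percent of the Qe charged, gamma

- the analysis behind the earlier runs scatters by 1 percentage point, standard deviation
- a reading or a percentage of Aj counts all its forms, free or not
- the earlier runs do not show what temperature does; that part of a forecast is a guess

In the north-east run, with equal charges, the last reading gives a rate κ, the rate constant times the Qe charge, where y is the fraction turned to Aj:

κ = y/((1 − y)·t) = 0.548 h⁻¹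

With E equivalents of Ze, Qe is the limiting reagent, and the fraction of Ze left over the fraction of Qe left grows as e^N. I fold the givens into one number:

N = κ·(E − 1)·t

Here t is the time at full strength, and N is the logarithm of that ratio. I count the feed of eta as lost, a guess, since the runs do not show temperature:

N = 1.10

Aj = E(e^N − 1)/(E·e^N − 1) = 79.9%

The south-west run, independent of κ, reads 79.0% at 2.00 h, which is that same N.

One number is not enough late on. At 5.00 h in the south-west run, N = 2.74 gives 96.7%, which is 2.8 percentage points above the reading. So for alpha I take the reading.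

For delta and gamma I count half of the feed as lost, and N = 1.92 gives 92.1% for each, so this N does not part these two.

The forecast names alpha, with 94% for alpha, 81% for eta, 89.5% for delta and 90% for gamma. It calls eta's number “the least certain”. Its figures for delta and gamma stand below my 92.1%, and its figure for eta stands above my 79.9%.

The flasks give 93.6% for alpha, 79.7% for eta, 86.7% for delta and 89.5% for gamma, so alpha comes out highest.

    Qe + Ze → Aj + Kj (k = 11.5 M⁻¹ h⁻¹, Ea = 89.0 kJ mol⁻¹)
    Ze + Aj → Xa + Kj (k = 4.08 M⁻¹ h⁻¹, Ea = 80.0 kJ mol⁻¹)
    Ze + Xa → Xo + Kj (k = 10.7 M⁻¹ h⁻¹, Ea = 84.0 kJ mol⁻¹)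
    Ej ⇌ Aj, rate k4*(cs4 - [Aj]) while solid is left; crystals form when [Aj] > cs4 (solubility = 1.20 mM, k = 78.2 h⁻¹)
    (constants at 90 °C)

At 5.00 h in eta, the step to Aj uses Ze 21 times as fast as the step from Aj to Xa. The fraction of Ze left over the fraction of Qe left in eta there is 3.12, against 3.00 from N. A neighbouring flask, eta with 0.020 M of Qe and the same equivalents of Ze, has N = 0.438, which reckons to 52.4% of Aj, and it holds 52.6%.

Readings and results come from a simulation on assumed constants.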